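**Strategy**

Everything rests on cutting the N1–C5 bond of the N-methylpyrrolidine that sits on C8 of flavone ring A. C5 is then the terminal methyl of an open-chain (R)-1-arylbutyl(methyl)amine, delta to nitrogen, so the single stereocentre (pyrrolidine C2) can be set earlier by sulfinamide-directed allylation of an 8-formylflavone. In one operation the key step shifts chlorine from nitrogen to that methyl by 1,5-hydrogen transfer, removes the acetates and closes the ring, giving the target itself. Its precursor is the N-chloro-N-methylamine of the flavone, with acetates on O5, O7 and O4' and the (1R)-butyl chain on C8.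

Key step: step 13

Remark: the (1R) outcome of step 7 assumes the usual chelated chair model for indium allylation of N-sulfinyl aldimines, in which the (S)-sulfinyl group directs attack to the Re face; because the aryl carbon outranks the chain carbon, this is the (R) descriptor that is carried through to C2 of the pyrrolidine.

**Route**

Step 1
Reactants: 1 1-[2,4-bis(benzyloxy)-6-hydroxyphenyl]ethan-1-one
Product: 3 1-[2,4-bis(benzyloxy)-3,6-dihydroxyphenyl]ethan-1-one, via aryl potassium sulfate 2 (not isolated)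
Conditions: K2S2O8, aq KOH, pyridine, 0 → 20 °C; then 2 M HCl, 70 °C, Ar
Reagents that add atoms: potassium peroxodisulfate, [K+].[K+].[O-]S(=O)(=O)OOS(=O)(=O)[O-]
Why: Elbs persulfate oxidation: the phenoxide attacks peroxodisulfate through the carbon para to the hydroxyl (between the two benzyloxy groups), and acid hydrolysis of the aryl sulfate 2 should free the hydroquinone without touching the benzyl ethers.

Step 2
Reactants: 3 1-[2,4-bis(benzyloxy)-3,6-dihydroxyphenyl]ethan-1-one
Product: 4 1-[2,4-bis(benzyloxy)-6-hydroxy-3-methoxyphenyl]ethan-1-one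
Conditions: MeI (1.1 equiv), K2CO3, acetone, 40 °C, Ar
Reagents that add atoms: iodomethane, CI
Why: Williamson ether synthesis made selective by the hydrogen bond that ties the 6-hydroxyl to the acetyl oxygen, so that only the new 3-hydroxyl is alkylated by one equivalent of iodomethane.

Step 3
Reactants: 4 1-[2,4-bis(benzyloxy)-6-hydroxy-3-methoxyphenyl]ethan-1-one; 5 4-(benzyloxy)benzoyl chloride
Product: 6 1-[2,4-bis(benzyloxy)-6-hydroxy-3-methoxyphenyl]-3-[4-(benzyloxy)phenyl]propane-1,3-dione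
Conditions: LiHMDS (3.3 equiv), THF, −78 °C; then 5, −78 → 20 °C; aq HCl work-up
Reagents that add atoms: none
Why: Claisen-type C-acylation of the lithium enolate of the phenoxide–enolate dianion by the aroyl chloride, the one-flask form of the Baker–Venkataraman route to o-hydroxyaryl 1,3-diketones.

Step 4
Reactants: 6 1-[2,4-bis(benzyloxy)-6-hydroxy-3-methoxyphenyl]-3-[4-(benzyloxy)phenyl]propane-1,3-dione
Product: 7 5,7-bis(benzyloxy)-2-[4-(benzyloxy)phenyl]-6-methoxy-4H-chromen-4-one
Conditions: NaOAc, AcOH, 115 °C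
Reagents that add atoms: none
Why: Cyclodehydration of the o-hydroxyaryl 1,3-diketone (closing stage of the Baker–Venkataraman flavone synthesis): the phenol adds to the enolised aroyl carbonyl and water is lost, in a buffered acid that should spare the acid-sensitive 5-O-benzyl ether.

Step 5
Reactants: 7 5,7-bis(benzyloxy)-2-[4-(benzyloxy)phenyl]-6-methoxy-4H-chromen-4-one
Product: 8 5,7-bis(benzyloxy)-2-[4-(benzyloxy)phenyl]-8-iodo-6-methoxy-4H-chromen-4-one
Conditions: NIS (1.1 equiv), CF3CO2H (0.3 equiv), MeCN/CH2Cl2, 0 → 20 °C, dark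
Reagents that add atoms: N-iodosuccinimide, O=C1CCC(=O)N1I
Why: Electrophilic aromatic iodination at C8, the only unsubstituted carbon of ring A, which is activated by O1 and O7 in ortho and O5 in para positions and is the known site of halogenation in 5,7-dialkoxyflavones.

Step 6
Reactants: 8 5,7-bis(benzyloxy)-2-[4-(benzyloxy)phenyl]-8-iodo-6-methoxy-4H-chromen-4-one
Product: 9 5,7-bis(benzyloxy)-2-[4-(benzyloxy)phenyl]-6-methoxy-4-oxo-4H-chromene-8-carbaldehyde
Conditions: PdCl2(dppp) (3 mol%), CO (3 bar), Et3SiH (2 equiv), Na2CO3, DMF, 90 °C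
Reagents that add atoms: carbon monoxide, [C-]#[O+]
Why: Palladium-catalysed reductive carbonylation (formylation) of an aryl iodide: oxidative addition, CO insertion and hydride transfer from the silane to the acylpalladium intermediate, none of which touches the benzyl ethers or the pyrone.

Step 7
Reactants: 9 5,7-bis(benzyloxy)-2-[4-(benzyloxy)phenyl]-6-methoxy-4-oxo-4H-chromene-8-carbaldehyde; 10 (S)-2-methylpropane-2-sulfinamide; 11 3-bromoprop-1-ene (allyl bromide)
Product: 13 (S)-N-[(1R)-1-{5,7-bis(benzyloxy)-2-[4-(benzyloxy)phenyl]-6-methoxy-4-oxo-4H-chromen-8-yl}but-3-en-1-yl]-2-methylpropane-2-sulfinamide, via sulfinyl aldimine 12 (not isolated)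
Conditions: Ti(OEt)4 (2.5 equiv), THF, 60 °C; then In powder (1.5 equiv), 11 (2 equiv), 60 °C
Reagents that add atoms: none
Why: Titanium-mediated condensation to the N-tert-butanesulfinyl aldimine followed by indium-mediated Barbier allylation; the C1 stereocentre is set by the (S)-sulfinyl group, since indium bound to the sulfinyl oxygen should deliver allyl through a six-membered chair transition state to the Re face of the (E)-imine and so give the (1R) configuration, while the weakly electrophilic pyrone carbonyl is left alone.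

Step 8
Reactants: 13 (S)-N-[(1R)-1-{5,7-bis(benzyloxy)-2-[4-(benzyloxy)phenyl]-6-methoxy-4-oxo-4H-chromen-8-yl}but-3-en-1-yl]-2-methylpropane-2-sulfinamide
Product: 14 (S)-N-[(1R)-1-{5,7-bis(benzyloxy)-2-[4-(benzyloxy)phenyl]-6-methoxy-4-oxo-4H-chromen-8-yl}but-3-en-1-yl]-N,2-dimethylpropane-2-sulfinamide
Conditions: LiHMDS (1.2 equiv), THF/DMF, −20 °C; MeI (1.5 equiv), −20 → 0 °C
Reagents that add atoms: iodomethane, CI
Why: N-alkylation of the lithium salt of a secondary sulfinamide with iodomethane, clean because every phenol is benzylated and the anionic nitrogen shields the adjacent benzylic hydrogen from deprotonation, so the stereocentre is kept.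

Step 9
Reactants: 14 (S)-N-[(1R)-1-{5,7-bis(benzyloxy)-2-[4-(benzyloxy)phenyl]-6-methoxy-4-oxo-4H-chromen-8-yl}but-3-en-1-yl]-N,2-dimethylpropane-2-sulfinamide
Product: 15 (S)-N-{(1R)-1-[5,7-dihydroxy-2-(4-hydroxyphenyl)-6-methoxy-4-oxo-4H-chromen-8-yl]butyl}-N,2-dimethylpropane-2-sulfinamide
Conditions: H2 (1–3 bar), 10% Pd/C, EtOAc/MeOH, 20 °C
Reagents that add atoms: none
Why: Heterogeneous catalytic hydrogenation saturates the terminal alkene and hydrogenolyses the three benzyl ethers, while the N-sulfinyl group, a poor leaving group on nitrogen, keeps the benzylic C–N bond from hydrogenolysis.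

Step 10
Reactants: 15 (S)-N-{(1R)-1-[5,7-dihydroxy-2-(4-hydroxyphenyl)-6-methoxy-4-oxo-4H-chromen-8-yl]butyl}-N,2-dimethylpropane-2-sulfinamide
Product: 16 4-{5,7-bis(acetyloxy)-6-methoxy-8-[(1R)-1-{methyl[(S)-2-methylpropane-2-sulfinyl]amino}butyl]-4-oxo-4H-chromen-2-yl}phenyl acetate
Conditions: Ac2O (6 equiv), pyridine, DMAP (cat.), 20 → 40 °C
Reagents that add atoms: acetic anhydride, CC(=O)OC(C)=O
Why: DMAP-catalysed O-acetylation of the three phenols, done while nitrogen still carries the sulfinyl group so that it cannot be acetylated.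

Step 11
Reactants: 16 4-{5,7-bis(acetyloxy)-6-methoxy-8-[(1R)-1-{methyl[(S)-2-methylpropane-2-sulfinyl]amino}butyl]-4-oxo-4H-chromen-2-yl}phenyl acetate
Product: 17 4-{5,7-bis(acetyloxy)-6-methoxy-8-[(1R)-1-(methylamino)butyl]-4-oxo-4H-chromen-2-yl}phenyl acetate hydrochloride
Conditions: HCl (4 M in dioxane, 3 equiv), CH2Cl2/Et2O, 0 °C; salt filtered, no basic work-up
Reagents that add atoms: hydrogen chloride, Cl
Why: Acidolysis of the sulfinamide N–S bond by anhydrous hydrogen chloride, which does not cleave aryl acetates and gives the amine as its hydrochloride, the form in which nitrogen cannot attack the neighbouring O7 acetate.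

Step 12
Reactants: 17 4-{5,7-bis(acetyloxy)-6-methoxy-8-[(1R)-1-(methylamino)butyl]-4-oxo-4H-chromen-2-yl}phenyl acetate hydrochloride
Product: 18 4-{5,7-bis(acetyloxy)-8-[(1R)-1-[chloro(methyl)amino]butyl]-6-methoxy-4-oxo-4H-chromen-2-yl}phenyl acetate
Conditions: NaOCl (aq, 1.3 equiv), AcOH/NaOAc buffer (pH 5), CH2Cl2, 0 °C, dark, 10 min; used at once
Reagents that add atoms: sodium hypochlorite, [Na+].[O-]Cl
Why: N-chlorination of a secondary amine by hypochlorous acid: at pH 5 only a trace of free amine is present at any moment and its capture by HOCl should be far faster than O-to-N acetyl transfer from O7, while the acetylated rings are too electron-poor for C-chlorination.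

Step 13
Reactants: 18 4-{5,7-bis(acetyloxy)-8-[(1R)-1-[chloro(methyl)amino]butyl]-6-methoxy-4-oxo-4H-chromen-2-yl}phenyl acetate
Product: 21 5,7-dihydroxy-2-(4-hydroxyphenyl)-6-methoxy-8-[(2R)-1-methylpyrrolidin-2-yl]-4H-chromen-4-one, via chloroalkylammonium triacetate 19 (not isolated), via chloroalkylamino triphenol salt 20 (not isolated)
Conditions: FeSO4·7H2O (10 mol%), CF3CO2H (0.03 M), Ar, dark, 20 → 40 °C; Me2S quench, evaporate; HCl (1.25 M in MeOH), 40 °C; evaporate; NaHCO3, MeOH/H2O, 20 °C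
Reagents that add atoms: none
Why: Divalent iron reduces the N-chloroammonium ion of 18 to an aminium radical, which takes a hydrogen atom from the terminal methyl (C4 of the butyl chain) through a six-membered transition state; the primary carbon radical then abstracts chlorine from a second N-chloroammonium ion and carries the chain to 19. This is a Hofmann–Löffler–Freytag reaction of an N-chloro-N-methylalkylamine in strong acid, started by an iron salt and not by light because the protonated flavone would absorb the radiation. Acidic methanolysis then removes the three acetates while nitrogen is still protonated, so no acetyl can shift from O7 to nitrogen, and bicarbonate finally frees the amine of 20, which displaces the primary chloride in a 5-exo-tet closure that forms the N1–C5 bond of the pyrrolidine. No stereocentre is created: C2 of the ring is the benzylic carbon set in step 7, its C–H bond lies alpha to a positively charged nitrogen and is polarity-mismatched for the electrophilic aminium radical, and its C–N bond is never broken. Site selectivity is needed for C4 over every other C–H bond and is secured by the chain length, which offers the 1,5 geometry only at the methyl group; acetylation of the phenols and protonation of the pyrone carbonyl keep the fully substituted ring A and ring B inert to chlorination and to the aminium radical.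

**Compound list**

1 | 1-[2,4-bis(benzyloxy)-6-hydroxyphenyl]ethan-1-one | CC(=O)c1c(O)cc(OCc2ccccc2)cc1OCc1ccccc1 | starting material
2 | potassium 3-acetyl-2,6-bis(benzyloxy)-4-hydroxyphenyl sulfate | CC(=O)c1c(O)cc(OCc2ccccc2)c(OS(=O)(=O)[O-])c1OCc1ccccc1.[K+] | intermediate (not isolated)
3 | 1-[2,4-bis(benzyloxy)-3,6-dihydroxyphenyl]ethan-1-one | CC(=O)c1c(O)cc(OCc2ccccc2)c(O)c1OCc1ccccc1 | intermediate
4 | 1-[2,4-bis(benzyloxy)-6-hydroxy-3-methoxyphenyl]ethan-1-one | CC(=O)c1c(O)cc(OCc2ccccc2)c(OC)c1OCc1ccccc1 | intermediate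
5 | 4-(benzyloxy)benzoyl chloride | O=C(Cl)c1ccc(OCc2ccccc2)cc1 | starting material
6 | 1-[2,4-bis(benzyloxy)-6-hydroxy-3-methoxyphenyl]-3-[4-(benzyloxy)phenyl]propane-1,3-dione | O=C(CC(=O)c1ccc(OCc2ccccc2)cc1)c1c(O)cc(OCc2ccccc2)c(OC)c1OCc1ccccc1 | intermediate
7 | 5,7-bis(benzyloxy)-2-[4-(benzyloxy)phenyl]-6-methoxy-4H-chromen-4-one | COc1c(OCc2ccccc2)cc2oc(-c3ccc(OCc4ccccc4)cc3)cc(=O)c2c1OCc1ccccc1 | intermediate
8 | 5,7-bis(benzyloxy)-2-[4-(benzyloxy)phenyl]-8-iodo-6-methoxy-4H-chromen-4-one | COc1c(OCc2ccccc2)c(I)c2oc(-c3ccc(OCc4ccccc4)cc3)cc(=O)c2c1OCc1ccccc1 | intermediate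
9 | 5,7-bis(benzyloxy)-2-[4-(benzyloxy)phenyl]-6-methoxy-4-oxo-4H-chromene-8-carbaldehyde | COc1c(OCc2ccccc2)c(C=O)c2oc(-c3ccc(OCc4ccccc4)cc3)cc(=O)c2c1OCc1ccccc1 | intermediate
10 | (S)-2-methylpropane-2-sulfinamide | CC(C)(C)[S@](=O)N | starting material
11 | 3-bromoprop-1-ene (allyl bromide) | C=CCBr | starting material
12 | (S)-N-[(E)-{5,7-bis(benzyloxy)-2-[4-(benzyloxy)phenyl]-6-methoxy-4-oxo-4H-chromen-8-yl}methylidene]-2-methylpropane-2-sulfinamide | CC(C)(C)[S@](=O)/N=C/c1c(OCc2ccccc2)c(OC)c(OCc2ccccc2)c2c(=O)cc(-c3ccc(OCc4ccccc4)cc3)oc12 | intermediate (not isolated)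
13 | (S)-N-[(1R)-1-{5,7-bis(benzyloxy)-2-[4-(benzyloxy)phenyl]-6-methoxy-4-oxo-4H-chromen-8-yl}but-3-en-1-yl]-2-methylpropane-2-sulfinamide | CC(C)(C)[S@](=O)N[C@H](CC=C)c1c(OCc2ccccc2)c(OC)c(OCc2ccccc2)c2c(=O)cc(-c3ccc(OCc4ccccc4)cc3)oc12 | intermediate
14 | (S)-N-[(1R)-1-{5,7-bis(benzyloxy)-2-[4-(benzyloxy)phenyl]-6-methoxy-4-oxo-4H-chromen-8-yl}but-3-en-1-yl]-N,2-dimethylpropane-2-sulfinamide | CC(C)(C)[S@](=O)N(C)[C@H](CC=C)c1c(OCc2ccccc2)c(OC)c(OCc2ccccc2)c2c(=O)cc(-c3ccc(OCc4ccccc4)cc3)oc12 | intermediate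
15 | (S)-N-{(1R)-1-[5,7-dihydroxy-2-(4-hydroxyphenyl)-6-methoxy-4-oxo-4H-chromen-8-yl]butyl}-N,2-dimethylpropane-2-sulfinamide | CC(C)(C)[S@](=O)N(C)[C@H](CCC)c1c(O)c(OC)c(O)c2c(=O)cc(-c3ccc(O)cc3)oc12 | intermediate
16 | 4-{5,7-bis(acetyloxy)-6-methoxy-8-[(1R)-1-{methyl[(S)-2-methylpropane-2-sulfinyl]amino}butyl]-4-oxo-4H-chromen-2-yl}phenyl acetate | CC(C)(C)[S@](=O)N(C)[C@H](CCC)c1c(OC(C)=O)c(OC)c(OC(C)=O)c2c(=O)cc(-c3ccc(OC(C)=O)cc3)oc12 | intermediate
17 | 4-{5,7-bis(acetyloxy)-6-methoxy-8-[(1R)-1-(methylamino)butyl]-4-oxo-4H-chromen-2-yl}phenyl acetate hydrochloride | CN[C@H](CCC)c1c(OC(C)=O)c(OC)c(OC(C)=O)c2c(=O)cc(-c3ccc(OC(C)=O)cc3)oc12.Cl | intermediate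
18 | 4-{5,7-bis(acetyloxy)-8-[(1R)-1-[chloro(methyl)amino]butyl]-6-methoxy-4-oxo-4H-chromen-2-yl}phenyl acetate | COc1c(OC(C)=O)c([C@H](N(C)Cl)CCC)c2oc(-c3ccc(OC(C)=O)cc3)cc(=O)c2c1OC(C)=O | intermediate (precursor of the key step)
19 | 4-{5,7-bis(acetyloxy)-8-[(1R)-4-chloro-1-(methylamino)butyl]-6-methoxy-4-oxo-4H-chromen-2-yl}phenyl acetate trifluoroacetate | CN[C@H](CCCCl)c1c(OC(C)=O)c(OC)c(OC(C)=O)c2c(=O)cc(-c3ccc(OC(C)=O)cc3)oc12.OC(=O)C(F)(F)F | intermediate (not isolated)
20 | 8-[(1R)-4-chloro-1-(methylamino)butyl]-5,7-dihydroxy-2-(4-hydroxyphenyl)-6-methoxy-4H-chromen-4-one hydrochloride | CN[C@H](CCCCl)c1c(O)c(OC)c(O)c2c(=O)cc(-c3ccc(O)cc3)oc12.Cl | intermediate (not isolated)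
21 | 5,7-dihydroxy-2-(4-hydroxyphenyl)-6-methoxy-8-[(2R)-1-methylpyrrolidin-2-yl]-4H-chromen-4-one | COc1c(O)c([C@H]2CCCN2C)c2oc(-c3ccc(O)cc3)cc(=O)c2c1O | target

**Step count and risks**

Total step count: 13. Longest linear sequence: 13 steps (1 → 21).

The three steps most likely to fail, most serious first:

Step 13. The radical chain may stall at the primary C–H bond, or the aminium radical may be lost through fragmentation of the benzylic C–C bond or through loss of HCl to an imine, so that C4 is never chlorinated. The fallback closes the same N1–C5 bond by substitution instead of C–H functionalisation and sets out from 14. Hydroboration of the terminal alkene (9-BBN, THF; then NaBO3·4H2O) should give the primary alcohol (S)-N-[(1R)-1-{5,7-bis(benzyloxy)-2-[4-(benzyloxy)phenyl]-6-methoxy-4-oxo-4H-chromen-8-yl}-4-hydroxybutyl]-N,2-dimethylpropane-2-sulfinamide F1. MsCl/Et3N converts it into the sulfinamide methanesulfonate F2. Anhydrous HCl in dioxane cleaves the sulfinyl group to the aminium chloride methanesulfonate F3. K2CO3 in MeCN then closes the ring by 5-exo-tet N-alkylation to 5,7-bis(benzyloxy)-2-[4-(benzyloxy)phenyl]-6-methoxy-8-[(2R)-1-methylpyrrolidin-2-yl]-4H-chromen-4-one F4. Hydrogenolysis of the three benzyl ethers (H2, Pd/C, EtOAc/MeOH) brings the route back at 21.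

Step 7. Facial selectivity in the allyl transfer may be low or inverted if O7 or O1 competes with the sulfinyl oxygen for indium, and addition to the doubly ortho-substituted aldimine may be slow. The fallback gives up auxiliary control for a racemic synthesis with separation of enantiomers and sets out from 9. Condensation with methylamine (THF, MgSO4) should give the N-methyl aldimine F5. Allylzinc bromide in THF at 0 °C adds to it to give the racemic N-methyl homoallylamine F6. Preparative chromatography on a chiral stationary phase isolates the (1R)-enantiomer F7, whose configuration would be assigned through a Mosher amide. Hydrogenation in the presence of one equivalent of HCl (H2, Pd/C, MeOH) saturates the alkene and removes the benzyl groups to give the triphenol amine hydrochloride F8. O-Acetylation under acid (AcCl in CF3CO2H, nitrogen protonated) followed by HCl in ether returns the route at 17.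

Step 12. Acetyl may migrate from O7 to nitrogen during the short life of the free amine, and the N-chloroamine may lose HCl to an imine before it is used. The fallback replaces the acetates by sulfonates, which do not transfer to nitrogen, and sets out from 15. MsCl/Et3N in CH2Cl2 should give the tris(methanesulfonate) sulfinamide F9. HCl in dioxane gives the amine hydrochloride F10. NCS with NaHCO3 in CH2Cl2 gives the N-chloroamine tris(methanesulfonate) F11. The iron-initiated rearrangement in CF3CO2H, as in step 13, gives the 4-chlorobutyl ammonium trifluoroacetate F12. K2CO3 in MeCN closes the pyrrolidine to the tris(methanesulfonate) of the target F13. Aqueous NaOH in MeOH at 40 °C under argon cleaves the three aryl sulfonates and the route is rejoined at 21.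

Further compounds
F1 | step 13 | (S)-N-[(1R)-1-{5,7-bis(benzyloxy)-2-[4-(benzyloxy)phenyl]-6-methoxy-4-oxo-4H-chromen-8-yl}-4-hydroxybutyl]-N,2-dimethylpropane-2-sulfinamide | CC(C)(C)[S@](=O)N(C)[C@H](CCCO)c1c(OCc2ccccc2)c(OC)c(OCc2ccccc2)c2c(=O)cc(-c3ccc(OCc4ccccc4)cc3)oc12
F2 | step 13 | (4R)-4-{5,7-bis(benzyloxy)-2-[4-(benzyloxy)phenyl]-6-methoxy-4-oxo-4H-chromen-8-yl}-4-{methyl[(S)-2-methylpropane-2-sulfinyl]amino}butyl methanesulfonate | CC(C)(C)[S@](=O)N(C)[C@H](CCCOS(C)(=O)=O)c1c(OCc2ccccc2)c(OC)c(OCc2ccccc2)c2c(=O)cc(-c3ccc(OCc4ccccc4)cc3)oc12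
F3 | step 13 | (4R)-4-{5,7-bis(benzyloxy)-2-[4-(benzyloxy)phenyl]-6-methoxy-4-oxo-4H-chromen-8-yl}-4-(methylamino)butyl methanesulfonate hydrochloride | CN[C@H](CCCOS(C)(=O)=O)c1c(OCc2ccccc2)c(OC)c(OCc2ccccc2)c2c(=O)cc(-c3ccc(OCc4ccccc4)cc3)oc12.Cl
F4 | step 13 | 5,7-bis(benzyloxy)-2-[4-(benzyloxy)phenyl]-6-methoxy-8-[(2R)-1-methylpyrrolidin-2-yl]-4H-chromen-4-one | COc1c(OCc2ccccc2)c([C@H]2CCCN2C)c2oc(-c3ccc(OCc4ccccc4)cc3)cc(=O)c2c1OCc1ccccc1
F5 | step 7 | (E)-1-{5,7-bis(benzyloxy)-2-[4-(benzyloxy)phenyl]-6-methoxy-4-oxo-4H-chromen-8-yl}-N-methylmethanimine | C/N=C/c1c(OCc2ccccc2)c(OC)c(OCc2ccccc2)c2c(=O)cc(-c3ccc(OCc4ccccc4)cc3)oc12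
F6 | step 7 | racemic 5,7-bis(benzyloxy)-2-[4-(benzyloxy)phenyl]-6-methoxy-8-[1-(methylamino)but-3-en-1-yl]-4H-chromen-4-one | CNC(CC=C)c1c(OCc2ccccc2)c(OC)c(OCc2ccccc2)c2c(=O)cc(-c3ccc(OCc4ccccc4)cc3)oc12
F7 | step 7 | 5,7-bis(benzyloxy)-2-[4-(benzyloxy)phenyl]-6-methoxy-8-[(1R)-1-(methylamino)but-3-en-1-yl]-4H-chromen-4-one | CN[C@H](CC=C)c1c(OCc2ccccc2)c(OC)c(OCc2ccccc2)c2c(=O)cc(-c3ccc(OCc4ccccc4)cc3)oc12
F8 | step 7 | 5,7-dihydroxy-2-(4-hydroxyphenyl)-6-methoxy-8-[(1R)-1-(methylamino)butyl]-4H-chromen-4-one hydrochloride | CN[C@H](CCC)c1c(O)c(OC)c(O)c2c(=O)cc(-c3ccc(O)cc3)oc12.Cl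
F9 | step 12 | 4-{6-methoxy-5,7-bis[(methanesulfonyl)oxy]-8-[(1R)-1-{methyl[(S)-2-methylpropane-2-sulfinyl]amino}butyl]-4-oxo-4H-chromen-2-yl}phenyl methanesulfonate | CC(C)(C)[S@](=O)N(C)[C@H](CCC)c1c(OS(C)(=O)=O)c(OC)c(OS(C)(=O)=O)c2c(=O)cc(-c3ccc(OS(C)(=O)=O)cc3)oc12
F10 | step 12 | 4-{6-methoxy-5,7-bis[(methanesulfonyl)oxy]-8-[(1R)-1-(methylamino)butyl]-4-oxo-4H-chromen-2-yl}phenyl methanesulfonate hydrochloride | CN[C@H](CCC)c1c(OS(C)(=O)=O)c(OC)c(OS(C)(=O)=O)c2c(=O)cc(-c3ccc(OS(C)(=O)=O)cc3)oc12.Cl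
F11 | step 12 | 4-{8-[(1R)-1-[chloro(methyl)amino]butyl]-6-methoxy-5,7-bis[(methanesulfonyl)oxy]-4-oxo-4H-chromen-2-yl}phenyl methanesulfonate | COc1c(OS(C)(=O)=O)c([C@H](N(C)Cl)CCC)c2oc(-c3ccc(OS(C)(=O)=O)cc3)cc(=O)c2c1OS(C)(=O)=O
F12 | step 12 | 4-{8-[(1R)-4-chloro-1-(methylamino)butyl]-6-methoxy-5,7-bis[(methanesulfonyl)oxy]-4-oxo-4H-chromen-2-yl}phenyl methanesulfonate trifluoroacetate | CN[C@H](CCCCl)c1c(OS(C)(=O)=O)c(OC)c(OS(C)(=O)=O)c2c(=O)cc(-c3ccc(OS(C)(=O)=O)cc3)oc12.OC(=O)C(F)(F)F
F13 | step 12 | 4-{6-methoxy-5,7-bis[(methanesulfonyl)oxy]-8-[(2R)-1-methylpyrrolidin-2-yl]-4-oxo-4H-chromen-2-yl}phenyl methanesulfonate | COc1c(OS(C)(=O)=O)c([C@H]2CCCN2C)c2oc(-c3ccc(OS(C)(=O)=O)cc3)cc(=O)c2c1OS(C)(=O)=O
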